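**Assumptions (one line each)**
- The target is read as the trans-(1S,2R) isomer: [(1S,2R)-7-hydroxy-1-(4-hydroxy-3-methoxyphenyl)-6-methoxy-1,2-dihydronaphthalene-2,3-diyl]dimethanol.
- O-TBS-vanillin (3) is bought as a catalogue compound (otherwise one extra silylation of vanillin). Succinaldehyde (6) is bought as its aqueous solution, extracted and distilled just before use; this is not counted as a step.

**Retrosynthetic overview**
1. Target 8 comes from dialdehyde 7 by 1,2-reduction of both CHO groups.
2. 7 comes from lactol 5 and succinaldehyde 6 in one amine-catalysed annulation. It forms C1–C2 (enamine 1,6-addition to a p-quinone methide, setting C1 and C2) and C3=C4 (aldol condensation).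
3. 5 is a masked o-formyl diaryl carbinol. Its C1–C8a bond comes from an aryllithium (from 6-bromovanillin) adding to O-silyl vanillin.
4. Both benzene rings are bought. A temporary phthalan (lactol) ring forms in step 2 and is opened in step 4, where the carbocyclic dihydronaphthalene ring is closed last.

**Route**

Step 1
Reactants: 1, 6-bromovanillin (2-bromo-4-hydroxy-5-methoxybenzaldehyde)
Product: 2, 2-bromo-4-[(tert-butyldimethylsilyl)oxy]-5-methoxybenzaldehyde
Conditions: TBSCl (1.2 equiv), imidazole (2 equiv), DMF, 0 °C → rt
Reagents that add atoms: tert-butyldimethylsilyl chloride, CC(C)(C)[Si](C)(C)Cl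
Why: Standard phenol silylation; it removes the acidic OH so the aryl bromide can be lithiated in step 2, and the silyl ether sits meta to the future C–Li so no retro-Brook shift is possible.

Step 2
Reactants: 2; 3, 4-[(tert-butyldimethylsilyl)oxy]-3-methoxybenzaldehyde (O-TBS-vanillin)
Product: 4, 5-[(tert-butyldimethylsilyl)oxy]-3-{4-[(tert-butyldimethylsilyl)oxy]-3-methoxyphenyl}-6-methoxy-1,3-dihydroisobenzofuran-1-ol (racemic, mixture of anomers)
Conditions: MeN(OMe)Li (1.1 equiv, from MeNHOMe·HCl + 2 n-BuLi), THF, –40 °C; n-BuLi (1.1 equiv), –78 °C; then 3, –78 → –20 °C; aq. NH4Cl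
Reagents that add atoms: none (the amide is released on work-up; both oxygens of the lactol come from the two aldehydes)
Why: In situ aldehyde protection as the lithium α-amino alkoxide, Br–Li exchange and aryllithium 1,2-addition to aldehyde 3 give, after hydrolysis, the o-formyl benzhydrol, which closes to the lactol; both stereocentres of 4 are uncontrolled and are erased in step 4.

Step 3
Reactants: 4
Product: 5, 3-(4-hydroxy-3-methoxyphenyl)-6-methoxy-1,3-dihydroisobenzofuran-1,5-diol (racemic, mixture of anomers)
Conditions: TBAF (2.4 equiv), AcOH (2.6 equiv), THF, 0 °C, 30 min; pH 7 buffer; used at once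
Reagents that add atoms: none
Why: Buffered fluoride desilylation of both aryl silyl ethers; buffering keeps the acid- and base-sensitive p-hydroxybenzhydryl lactol intact.

Step 4
Reactants: 5; 6, succinaldehyde (butanedial, 3 equiv, added over 6 h)
Product: 7, (1S,2R)-7-hydroxy-1-(4-hydroxy-3-methoxyphenyl)-6-methoxy-1,2-dihydronaphthalene-2,3-dicarbaldehyde (trans)
Conditions: (R)-α,α-diphenylprolinol trimethylsilyl ether (20 mol %), ClCH2CO2H (20 mol %), MeCN, 0 °C → rt, Ar; not isolated, taken directly into step 5
Reagents that add atoms: succinaldehyde (reactant 6), O=CCCC=O
Why: Proposed new method: an aminocatalytic formal (4+2) annulation in which acid-promoted dehydration of ring-opened 5 gives an o-formylaryl p-quinone methide (1,4-bis-electrophile) and succinaldehyde acts as a 1,2-bis-nucleophile through two successive enamines. The first enamine adds 1,6 to the quinone methide carbon through its Re face (left open by the (R)-catalyst), forming C1–C2 and setting C2 as R; C1 is set as S in the same bond-forming event by the approach that keeps the quinone ring anti to the bulky enamine terminus (trans). The second enamine closes the ring by intramolecular aldol condensation onto the aryl aldehyde to give the C3=C4 enal, and the aldol-first order converges on the same product. The closest known reaction types are secondary-amine-catalysed enamine 1,6-additions of simple aldehydes to stabilised p-quinone methides and amine-catalysed Michael/aldol-condensation dominos of succinaldehyde.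

Step 5
Reactants: 7
Product: 8, [(1S,2R)-7-hydroxy-1-(4-hydroxy-3-methoxyphenyl)-6-methoxy-1,2-dihydronaphthalene-2,3-diyl]dimethanol (target)
Conditions: NaBH4 (5 equiv), CeCl3·7H2O (1.5 equiv), MeOH added to the step-4 mixture, –40 → 0 °C; aq. NH4Cl; chromatography (removes any cis diol), recrystallisation
Reagents that add atoms: none (hydride and protons only)
Why: Luche 1,2-reduction converts the enal and the saturated aldehyde to the two primary alcohols without touching the styrenic C3=C4 bond; reducing at once at low temperature freezes the epimerisable C2 centre, and C1 is not epimerisable.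

**Compound list**
1 | 6-bromovanillin (2-bromo-4-hydroxy-5-methoxybenzaldehyde) | O=Cc1cc(OC)c(O)cc1Br | starting material
2 | 2-bromo-4-[(tert-butyldimethylsilyl)oxy]-5-methoxybenzaldehyde | O=Cc1cc(OC)c(O[Si](C)(C)C(C)(C)C)cc1Br | intermediate
3 | 4-[(tert-butyldimethylsilyl)oxy]-3-methoxybenzaldehyde | O=Cc1ccc(O[Si](C)(C)C(C)(C)C)c(OC)c1 | starting material
4 | bis-TBS lactol (racemic, anomeric mixture) | OC1OC(c2ccc(O[Si](C)(C)C(C)(C)C)c(OC)c2)c2cc(O[Si](C)(C)C(C)(C)C)c(OC)cc21 | intermediate
5 | 3-(4-hydroxy-3-methoxyphenyl)-6-methoxy-1,3-dihydroisobenzofuran-1,5-diol (racemic, anomeric mixture) | OC1OC(c2ccc(O)c(OC)c2)c2cc(O)c(OC)cc21 | intermediate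
6 | succinaldehyde (butanedial) | O=CCCC=O | starting material
7 | (1S,2R)-7-hydroxy-1-(4-hydroxy-3-methoxyphenyl)-6-methoxy-1,2-dihydronaphthalene-2,3-dicarbaldehyde | COc1cc([C@H]2c3cc(O)c(OC)cc3C=C(C=O)[C@@H]2C=O)ccc1O | intermediate
8 | [(1S,2R)-7-hydroxy-1-(4-hydroxy-3-methoxyphenyl)-6-methoxy-1,2-dihydronaphthalene-2,3-diyl]dimethanol | COc1cc([C@H]2c3cc(O)c(OC)cc3C=C(CO)[C@@H]2CO)ccc1O | target

**Totals**
- Total step count: 5 (steps 4 and 5 are run in one pot, so four isolations).
- Longest linear sequence: 5 steps, from 1.

**Three steps most likely to fail, with fallbacks**

1. Step 4 (proposed annulation).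
   - Risks: succinaldehyde self-aldol; quinone methide oligomerisation or isobenzofuran formation from the lactol; incomplete control of C1 (cis isomer); C2 epimerisation or air oxidation of 7 to the naphthalene.
   - Fallback (known chemistry): set C1 alone by a bifunctional squaramide- or phase-transfer-catalysed enantioselective 1,6-addition of dimethyl malonate to the same p-quinone methide. Then build the ring conventionally: C-alkylation of the malonate carbon with methyl bromoacetate, base-mediated intramolecular aldol condensation onto the o-CHO (C3=C4), Krapcho removal of one ester with equilibration of C2 to trans, and DIBAL-H reduction of the two esters.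

2. Step 2 (in situ protection / Br–Li exchange / addition).
   - Risks: incomplete amino-alkoxide formation leading to butyl addition to the aldehyde; attack at silicon.
   - Fallback: reverse the polarity and introduce the formyl group last. Add the Grignard reagent of TBS-protected 4-bromo-2-methoxyphenol to TBS-protected 6-bromoisovanillin (2-bromo-5-hydroxy-4-methoxybenzaldehyde). Then carry out Br–Li exchange on the resulting bromo-benzhydrol (as its alkoxide) and quench with DMF to reach the same lactol 4.

3. Step 3 (release and handling of free bis-phenol lactol 5).
   - Risk: 5 can ionise to the quinone methide and self-condense on silica or on standing.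
   - Fallback: change the quinone methide precursor. Convert crude 5 with p-toluenesulfinic acid into the bench-stable o-formyl 4-hydroxybenzhydryl sulfone. Release the quinone methide from it in step 4 with mild base (sulfinate elimination) in place of acid-promoted dehydration of the lactol.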